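**Assumption:** the target has no stereocentre or stereoaxis, so it is achiral. The "single enantiomer" requirement is met trivially and no step needs stereocontrol.

## Retrosynthetic overview
1. The usual o-hydroxyacetophenone routes (Baker–Venkataraman, or chalcone then oxidative cyclisation) are avoided. Instead, the C4–C4a and O1–C2 bonds are cut together in a one-step [3+3] pyrone annulation.
2. The fragments are unprotected 3,4,5-trimethoxycatechol and commercial ethyl 3,4,5-trimethoxybenzoylacetate, which acts as an aroylketene equivalent.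
3. The catechol has a single aromatic C–H, and it lies ortho to only one of the two OH groups. This fixes the regiochemistry and leaves the other OH as the free 8-OH, so no protecting groups are needed.
4. The catechol comes from commercial 3,4,5-trimethoxyphenol by ortho-selective oxygenation with IBX, followed by reduction of the o-quinone.
5. Ring order: rings A and B are purchased, and ring C (the pyrone) is formed last.

## Route

Step 1
Reactants: 1 3,4,5-trimethoxyphenol
Product: 2 3,4,5-trimethoxy-1,2-benzoquinone
Conditions: IBX (1.05 equiv), DMF, rt, dark, 1–2 h; dilute with CH2Cl2, quick cold aq NaHCO3 wash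
Reagents that add atoms: IBX (2-iodoxybenzoic acid), O=C1OI(=O)(O)c2ccccc21
Why: This is an IBX ortho-oxygenation of an electron-rich phenol, in which the aryloxy-I(V) adduct delivers oxygen intramolecularly to one of the two equivalent ortho carbons and the resulting I(III) catecholate collapses to the o-quinone, so the ipso/para attack that gives 2,6-dimethoxy-p-benzoquinone with outer-sphere oxidants is avoided.

Step 2
Reactants: 2 3,4,5-trimethoxy-1,2-benzoquinone
Product: 3 3,4,5-trimethoxybenzene-1,2-diol
Conditions: Na2S2O4 (aq, excess), EtOAc, rt, Ar, shake until the red colour is gone; dry, concentrate under Ar and use at once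
Reagents that add atoms: none
Why: This is a dithionite quinone-to-catechol reduction, a fast two-electron, two-proton process that leaves the methyl ethers untouched, and the storable quinone is converted to the air-sensitive catechol only just before use.

Step 3
Reactants: 3 3,4,5-trimethoxybenzene-1,2-diol; 4 ethyl 3-(3,4,5-trimethoxyphenyl)-3-oxopropanoate (2 equiv)
Product: 7 8-hydroxy-5,6,7,3',4',5'-hexamethoxyflavone, via aroylketene 5 (not isolated), via o-hydroxyaryl 1,3-diketone 6 (not isolated)
Conditions: Ph2O (degassed), 245–250 °C, Ar sweep, short-path removal of EtOH/H2O, 2–3 h; cool, precipitate with hexane, chromatograph, recrystallise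
Reagents that add atoms: none
Why: This is a Mentzer thermal flavone synthesis (acid-free Simonis-type condensation), in which 4 loses EtOH to give aroylketene 5, reversible O-acylation funnels into C-acylation at the only free ring carbon (ortho to OH and OMe, para to OMe), and diketone 6 dehydrates irreversibly through the one adjacent OH to give the pyrone, while omitting acid suppresses the Pechmann 4-arylcoumarin pathway.

**Route check**
- Mass balance for step 3: C9H12O5 + C14H18O6 → C21H22O9 + C2H6O + H2O.
- Atom mapping from catechol to flavone: C6→C4a, C1→C8a, C2→C8 (OH), C3→C7 (OMe), C4→C6 (OMe), C5→C5 (OMe). This matches the target SMILES.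
- No stereocentres are created anywhere in the route.

## Compound list
1 | 3,4,5-trimethoxyphenol | COc1cc(O)cc(OC)c1OC | starting material
2 | 3,4,5-trimethoxy-1,2-benzoquinone | O=C1C=C(OC)C(OC)=C(OC)C1=O | intermediate
3 | 3,4,5-trimethoxybenzene-1,2-diol | Oc1cc(OC)c(OC)c(OC)c1O | intermediate
4 | ethyl 3-(3,4,5-trimethoxyphenyl)-3-oxopropanoate | CCOC(=O)CC(=O)c1cc(OC)c(OC)c(OC)c1 | starting material
5 | 3-(3,4,5-trimethoxyphenyl)-3-oxoprop-1-en-1-one (aroylketene) | COc1cc(C(=O)C=C=O)cc(OC)c1OC | intermediate
6 | 1-(2,3-dihydroxy-4,5,6-trimethoxyphenyl)-3-(3,4,5-trimethoxyphenyl)propane-1,3-dione | COc1cc(C(=O)CC(=O)c2c(O)c(O)c(OC)c(OC)c2OC)cc(OC)c1OC | intermediate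
7 | 8-hydroxy-5,6,7,3',4',5'-hexamethoxyflavone | COc1cc(-c2cc(=O)c3c(OC)c(OC)c(OC)c(O)c3o2)cc(OC)c1OC | target

**Total step count:** 3. **Longest linear sequence:** 3 (1 → 2 → 3 → 7).

## Steps most likely to fail, with fallbacks

**Step 3 (highest risk).**
- Risks: an oxidisable catechol is held at 250 °C. Competing processes are ketene dimerisation, decarboxylation of 4 by the released water, and O-acylated or ketal dead ends.
- Fallback: this sets out from 3 and returns at 7 by stepwise ring construction.
  - C-Acetylate 3 with AcOH/BF3·OEt2 (Friedel–Crafts/Fries) to give 1-(2,3-dihydroxy-4,5,6-trimethoxyphenyl)ethanone F3.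
  - Acylate both phenols with 3,4,5-trimethoxybenzoyl chloride in pyridine to give 3-acetyl-4,5,6-trimethoxy-1,2-phenylene bis(3,4,5-trimethoxybenzoate) F4.
  - Carry out the Baker–Venkataraman shift with KOH/pyridine. Only the ester ortho to the acetyl group can be reached, which gives 2-hydroxy-4,5,6-trimethoxy-3-[3-oxo-3-(3,4,5-trimethoxyphenyl)propanoyl]phenyl 3,4,5-trimethoxybenzoate F5.
  - Cyclodehydrate with H2SO4/AcOH to give 5,6,7,3',4',5'-hexamethoxyflavon-8-yl 3,4,5-trimethoxybenzoate F6.
  - Methanolyse the remaining ester, which has protected the 8-OH throughout, with K2CO3/MeOH to give 7.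

**Step 1.**
- Risks: loss of the 4-OMe group could give the p-quinone, and the vinylogous-ester quinone could hydrolyse or dimerise.
- Fallback: this sets out from 1 and returns at 3, bypassing 2, so that the oxygen is introduced through a carbon handle.
  - Ortho-formylate 1 with MgCl2/Et3N/paraformaldehyde in MeCN to give 2-hydroxy-4,5,6-trimethoxybenzaldehyde F1.
  - Carry out a Dakin oxidation (H2O2, aq NaOH, Ar, then acidify) to give catechol 3.

**Step 2.**
- Risk: the catechol may re-oxidise during isolation and drying.
- Fallback: this sets out from 2 and returns at 3.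
  - Reductively acetylate 2 with Zn, Ac2O and NaOAc to trap the catechol as the air-stable, purifiable 3,4,5-trimethoxy-1,2-phenylene diacetate F2.
  - Release 3 with K2CO3 in degassed MeOH, acidify under Ar, and take it directly into step 3.

## Further compounds
F1 | step 1 | 2-hydroxy-4,5,6-trimethoxybenzaldehyde | O=Cc1c(O)cc(OC)c(OC)c1OC
F2 | step 2 | 3,4,5-trimethoxy-1,2-phenylene diacetate | CC(=O)Oc1cc(OC)c(OC)c(OC)c1OC(C)=O
F3 | step 3 | 1-(2,3-dihydroxy-4,5,6-trimethoxyphenyl)ethanone | CC(=O)c1c(O)c(O)c(OC)c(OC)c1OC
F4 | step 3 | 3-acetyl-4,5,6-trimethoxy-1,2-phenylene bis(3,4,5-trimethoxybenzoate) | CC(=O)c1c(OC(=O)c2cc(OC)c(OC)c(OC)c2)c(OC(=O)c2cc(OC)c(OC)c(OC)c2)c(OC)c(OC)c1OC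
F5 | step 3 | 2-hydroxy-4,5,6-trimethoxy-3-[3-oxo-3-(3,4,5-trimethoxyphenyl)propanoyl]phenyl 3,4,5-trimethoxybenzoate | COc1cc(C(=O)CC(=O)c2c(O)c(OC(=O)c3cc(OC)c(OC)c(OC)c3)c(OC)c(OC)c2OC)cc(OC)c1OC
F6 | step 3 | 5,6,7,3',4',5'-hexamethoxyflavon-8-yl 3,4,5-trimethoxybenzoate | COc1cc(-c2cc(=O)c3c(OC)c(OC)c(OC)c(OC(=O)c4cc(OC)c(OC)c(OC)c4)c3o2)cc(OC)c1OC
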